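**Plan**

1. The hardest feature is C3. It is a tertiary, benzylic C–H next to the C4 ketone and epimerises with base, so it must be made late and under neutral conditions, together with ring C and with the acid-sensitive 2,2-dimethylpyran on ring B already present.
2. Retrosynthetic cuts, in order: O–Si (7-O, 3′-O) and 5-O–CH3; then C2–C3 of ring C (key cut: C2 goes back to an aryl OCH3 carbon, C3 to a carbene); C3=N2; C3–C1′ (enolate arylation); C4–C4a (aryllithium acylation); the pyran ring of ring B (propargyl Claisen cascade).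
3. Enabling feature: C2 is a CH2 bound only to O1 and C3, so it is a methyl-ether carbon in disguise. O1 and 5-O flank C4a symmetrically on the phloroglucinol ring A, so in a 2,6-dimethoxyaryl ketone the two OMe groups are equivalent, and their six hydrogens are the only C–H bonds a carbene at C3 can reach.
4. Forward order: the ring A ketone (2 steps) and the bromochromene of ring B (pyran closed first, 4 steps) are joined at C3–C1′. The CH2 is turned into C=N2, ring C closes last by enantioselective C–H insertion, and two base-free deprotections follow.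
5. Stereochemistry: (3S) comes from the chiral dirhodium catalyst in the insertion, which delivers H and C2 to one face of the carbene carbon. No later step uses base.

Key step: step 9

Assumption: the sense of induction of Rh2(PTAD)4 on this substrate class cannot be derived from precedent. The catalyst enantiomer that gives the (3S) product is meant.

**Route**

Step 1
Reactants: 1 3,5-dimethoxyphenol
Product: 2 (3,5-dimethoxyphenoxy)triisopropylsilane
Conditions: TIPSCl, imidazole, DMF, rt
Reagents that add atoms: triisopropylsilyl chloride, CC(C)[Si](Cl)(C(C)C)C(C)C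
Why: Imidazole-promoted silylation of a phenol; the bulky, poorly coordinating OTIPS group is chosen to shield its two neighbouring ring positions in the lithiation of step 2.

Step 2
Reactants: 2 (3,5-dimethoxyphenoxy)triisopropylsilane; 3 N-methoxy-N-methylacetamide
Product: 5 1-[2,6-dimethoxy-4-(triisopropylsilyloxy)phenyl]ethan-1-one, via [2,6-dimethoxy-4-(triisopropylsilyloxy)phenyl]lithium 4 (not isolated)
Conditions: n-BuLi, THF, 0 °C → rt; then 3, −78 °C → rt; 1 M HCl quench
Reagents that add atoms: n-butyllithium, [Li]CCCC (lithium of 4 only)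
Why: Directed ortho-metalation at the C–H between the two methoxy groups (most acidic, doubly coordinated, the other two sites shielded by OTIPS), followed by a Weinreb ketone synthesis that stops at the ketone.

Step 3
Reactants: 6 4-bromo-2-methoxyphenol; 7 3-chloro-3-methylbut-1-yne
Product: 8 4-bromo-2-methoxy-1-[(2-methylbut-3-yn-2-yl)oxy]benzene
Conditions: CuCl2·2H2O (cat.), DBU, MeCN, 0 °C
Reagents that add atoms: none
Why: Copper-catalysed O-alkylation of a phenol with a tertiary propargylic chloride, the standard entry to aryl 1,1-dimethylpropargyl ethers, takes place at the only free OH of 6.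

Step 4
Reactants: 8 4-bromo-2-methoxy-1-[(2-methylbut-3-yn-2-yl)oxy]benzene
Product: 9 6-bromo-8-methoxy-2,2-dimethyl-2H-chromene
Conditions: PhNEt2, 185 °C
Reagents that add atoms: none
Why: Aromatic propargyl Claisen rearrangement, tautomerisation, 1,5-hydrogen shift and oxa-6π electrocyclisation occur in one thermal operation, and because the other ortho position carries OMe only one chromene can form, with Br para to the ring oxygen.

Step 5
Reactants: 9 6-bromo-8-methoxy-2,2-dimethyl-2H-chromene
Product: 10 6-bromo-2,2-dimethyl-2H-chromen-8-ol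
Conditions: NaSEt, DMF, 120 °C; then 1 M HCl
Reagents that add atoms: none
Why: Thiolate SN2 demethylation of an aryl methyl ether; the methyl carbon is the only unhindered sp3 C–O carbon (the other is tertiary), and the basic medium spares the acid-sensitive chromene.

Step 6
Reactants: 10 6-bromo-2,2-dimethyl-2H-chromen-8-ol
Product: 11 [(6-bromo-2,2-dimethyl-2H-chromen-8-yl)oxy]triisopropylsilane
Conditions: TIPSCl, imidazole, DMF, rt → 40 °C
Reagents that add atoms: triisopropylsilyl chloride, CC(C)[Si](Cl)(C(C)C)C(C)C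
Why: Imidazole-promoted silylation; the exchange of methyl for TIPS gives a group without activated C–H bonds for step 9 that fluoride can remove at the end without Lewis acid next to the pyran oxygen.

Step 7
Reactants: 5 1-[2,6-dimethoxy-4-(triisopropylsilyloxy)phenyl]ethan-1-one; 11 [(6-bromo-2,2-dimethyl-2H-chromen-8-yl)oxy]triisopropylsilane
Product: 12 1-[2,6-dimethoxy-4-(triisopropylsilyloxy)phenyl]-2-[2,2-dimethyl-8-(triisopropylsilyloxy)-2H-chromen-6-yl]ethan-1-one
Conditions: Pd2(dba)3 (cat.), Xantphos (cat.), K3PO4, toluene, 90 °C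
Reagents that add atoms: none
Why: Palladium-catalysed α-arylation of a methyl ketone enolate (Buchwald–Hartwig type); the wide-bite-angle ligand and the weak, insoluble base favour monoarylation and spare the aryl silyl ethers.

Step 8
Reactants: 12 1-[2,6-dimethoxy-4-(triisopropylsilyloxy)phenyl]-2-[2,2-dimethyl-8-(triisopropylsilyloxy)-2H-chromen-6-yl]ethan-1-one
Product: 13 2-diazo-1-[2,6-dimethoxy-4-(triisopropylsilyloxy)phenyl]-2-[2,2-dimethyl-8-(triisopropylsilyloxy)-2H-chromen-6-yl]ethan-1-one
Conditions: p-ABSA, DBU, dry MeCN–THF, 0 °C → rt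
Reagents that add atoms: 4-acetamidobenzenesulfonyl azide, CC(=O)Nc1ccc(cc1)S(=O)(=O)N=[N+]=[N-]
Why: Regitz diazo transfer to the doubly activated (benzylic and α-keto) methylene group, the usual way to α-aryl-α-diazoketones.

Step 9
Reactants: 13 2-diazo-1-[2,6-dimethoxy-4-(triisopropylsilyloxy)phenyl]-2-[2,2-dimethyl-8-(triisopropylsilyloxy)-2H-chromen-6-yl]ethan-1-one
Product: 14 (3S)-5-methoxy-7-(triisopropylsilyloxy)-3-[2,2-dimethyl-8-(triisopropylsilyloxy)-2H-chromen-6-yl]chroman-4-one
Conditions: Rh2(PTAD)4 (1 mol %, enantiomer chosen for the configuration of 14), 4 Å MS, 2,2-dimethylbutane, 50 °C, slow addition of 13 (syringe pump, final ca. 0.01 M)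
Reagents that add atoms: none
Why: Proposed new method: the catalyst expels N2 from 13 and gives a donor/acceptor rhodium carbene at C3 (donor: p-alkoxyaryl ring B, acceptor: aroyl group), which inserts through a concerted, asynchronous three-centre transition state with hydride-transfer character into a C–H bond of an ortho OCH3 group, so that the methyl carbon becomes C2 and its hydrogen ends on C3. The closest known reaction types are the Rh(II)-catalysed 1,6-insertion of o-alkoxyaryl α-diazoketones next to the ether oxygen (chroman-4-ones), the 1,5-insertion of aryldiazoacetates into aryl OCH3 groups (dihydrobenzofurans) and the enantioselective intermolecular insertion of donor/acceptor carbenes into methyl ethers; not yet shown are the α-aryl diazoketone, the primary OCH3 site in the 1,6 mode and a stereocentre on the carbene carbon alone. Ring C closes in the 1,6-insertion mode (six-membered transition state C3–C4–C4a–C8a–O1–CH3), and the usually faster 1,5 mode is not available because the 1,5 atom is the ether oxygen, which bears no hydrogen. C3 is controlled by the catalyst alone: the four phthalimido-adamantylglycinate ligands shield one face of the carbene, C2 and H are delivered to the open face in the same event, and neither acid nor base is present that could epimerise the product. The step needs chemoselectivity for OCH3 over all other sites, and the substrate secures it: both ortho positions of ring A carry OMe and are equivalent by rotation about the C4–C4a bond, their six hydrogens are the only C–H bonds within reach, the oxonium ylide at the ether oxygen forms reversibly and has only a slow 1,2-methyl shift as exit, and the TIPS groups offer no activated C–H bond. Slow addition at high dilution should hold back dimerisation and intermolecular attack on the hindered, gem-dimethyl-flanked chromene double bond, and the two TIPS groups make 13 soluble in the hydrocarbon solvent in which this catalyst class is most selective.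

Step 10
Reactants: 14 (3S)-5-methoxy-7-(triisopropylsilyloxy)-3-[2,2-dimethyl-8-(triisopropylsilyloxy)-2H-chromen-6-yl]chroman-4-one
Product: 15 (3S)-5-hydroxy-7-(triisopropylsilyloxy)-3-[2,2-dimethyl-8-(triisopropylsilyloxy)-2H-chromen-6-yl]chroman-4-one
Conditions: BCl3 (1.5 equiv), CH2Cl2, −78 → −20 °C; then ice-water
Reagents that add atoms: none
Why: Chelation-controlled aryl methyl ether cleavage: boron binds the C4 carbonyl oxygen and the peri 5-OMe oxygen and chloride removes the methyl group, while O1–C2, the pyran ether (shielded by the neighbouring OTIPS) and the silyl ethers cannot chelate, and the absence of base at low temperature should keep C3 intact.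

Step 11
Reactants: 15 (3S)-5-hydroxy-7-(triisopropylsilyloxy)-3-[2,2-dimethyl-8-(triisopropylsilyloxy)-2H-chromen-6-yl]chroman-4-one
Product: 16 (3S)-5,7-dihydroxy-3-(8-hydroxy-2,2-dimethyl-2H-chromen-6-yl)chroman-4-one (CNP0298948.1)
Conditions: HF·pyridine, pyridine, THF, 0 °C → rt
Reagents that add atoms: none
Why: Fluoride-driven cleavage of both aryl silyl ethers in a weakly acidic buffered medium, in which no phenoxide or enolate builds up, so C3 should not epimerise and the chromene should not be protonated.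

**Compound list**

1 | 3,5-dimethoxyphenol | COc1cc(O)cc(OC)c1 | starting material
2 | (3,5-dimethoxyphenoxy)triisopropylsilane | COc1cc(O[Si](C(C)C)(C(C)C)C(C)C)cc(OC)c1 | intermediate
3 | N-methoxy-N-methylacetamide | CC(=O)N(C)OC | starting material
4 | [2,6-dimethoxy-4-(triisopropylsilyloxy)phenyl]lithium | [Li]c1c(OC)cc(O[Si](C(C)C)(C(C)C)C(C)C)cc1OC | intermediate
5 | 1-[2,6-dimethoxy-4-(triisopropylsilyloxy)phenyl]ethan-1-one | CC(=O)c1c(OC)cc(O[Si](C(C)C)(C(C)C)C(C)C)cc1OC | intermediate
6 | 4-bromo-2-methoxyphenol | COc1cc(Br)ccc1O | starting material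
7 | 3-chloro-3-methylbut-1-yne | CC(C)(Cl)C#C | starting material
8 | 4-bromo-2-methoxy-1-[(2-methylbut-3-yn-2-yl)oxy]benzene | COc1cc(Br)ccc1OC(C)(C)C#C | intermediate
9 | 6-bromo-8-methoxy-2,2-dimethyl-2H-chromene | CC1(C)C=Cc2cc(Br)cc(OC)c2O1 | intermediate
10 | 6-bromo-2,2-dimethyl-2H-chromen-8-ol | CC1(C)C=Cc2cc(Br)cc(O)c2O1 | intermediate
11 | [(6-bromo-2,2-dimethyl-2H-chromen-8-yl)oxy]triisopropylsilane | CC1(C)C=Cc2cc(Br)cc(O[Si](C(C)C)(C(C)C)C(C)C)c2O1 | intermediate
12 | 1-[2,6-dimethoxy-4-(triisopropylsilyloxy)phenyl]-2-[2,2-dimethyl-8-(triisopropylsilyloxy)-2H-chromen-6-yl]ethan-1-one | COc1cc(O[Si](C(C)C)(C(C)C)C(C)C)cc(OC)c1C(=O)Cc1cc2C=CC(C)(C)Oc2c(O[Si](C(C)C)(C(C)C)C(C)C)c1 | intermediate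
13 | 2-diazo-1-[2,6-dimethoxy-4-(triisopropylsilyloxy)phenyl]-2-[2,2-dimethyl-8-(triisopropylsilyloxy)-2H-chromen-6-yl]ethan-1-one | COc1cc(O[Si](C(C)C)(C(C)C)C(C)C)cc(OC)c1C(=O)C(=[N+]=[N-])c1cc2C=CC(C)(C)Oc2c(O[Si](C(C)C)(C(C)C)C(C)C)c1 | intermediate
14 | (3S)-5-methoxy-7-(triisopropylsilyloxy)-3-[2,2-dimethyl-8-(triisopropylsilyloxy)-2H-chromen-6-yl]chroman-4-one | CC1(C)C=Cc2cc([C@H]3COc4cc(O[Si](C(C)C)(C(C)C)C(C)C)cc(OC)c4C3=O)cc(O[Si](C(C)C)(C(C)C)C(C)C)c2O1 | intermediate
15 | (3S)-5-hydroxy-7-(triisopropylsilyloxy)-3-[2,2-dimethyl-8-(triisopropylsilyloxy)-2H-chromen-6-yl]chroman-4-one | CC1(C)C=Cc2cc([C@H]3COc4cc(O[Si](C(C)C)(C(C)C)C(C)C)cc(O)c4C3=O)cc(O[Si](C(C)C)(C(C)C)C(C)C)c2O1 | intermediate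
16 | (3S)-5,7-dihydroxy-3-(8-hydroxy-2,2-dimethyl-2H-chromen-6-yl)chroman-4-one | CC1(C)C=Cc2cc([C@H]3COc4cc(O)cc(O)c4C3=O)cc(O)c2O1 | target

**Step count**

Total step count: 11. Longest linear sequence: 9 (steps 3–11, from 6 to 16).

**Steps most likely to fail**

Step 9 (Proposed new method). The carbene may leave by other channels: attack of the ether oxygen with methyl shift or loss of methyl, a Wolff-type shift, dimerisation, or intermolecular attack on the chromene double bond. The catalyst may also discriminate poorly between the two carbene faces.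

The fallback uses known chemistry only and runs from 12 back to 14. BCl3 (1.1 equiv, CH2Cl2, −78 °C) removes one of the two equivalent methyl groups next to the ketone and should give 1-[2-hydroxy-6-methoxy-4-(triisopropylsilyloxy)phenyl]-2-[2,2-dimethyl-8-(triisopropylsilyloxy)-2H-chromen-6-yl]ethan-1-one F1. DMF dimethyl acetal (toluene, 90 °C) adds C2 and closes ring C to the isoflavone 5-methoxy-7-(triisopropylsilyloxy)-3-[2,2-dimethyl-8-(triisopropylsilyloxy)-2H-chromen-6-yl]-4H-chromen-4-one F2. Asymmetric transfer hydrogenation (RuCl[(S,S)-TsDPEN](p-cymene), HCO2H–Et3N, rt → 40 °C) saturates C2=C3 and then reduces C4=O while C3 equilibrates (dynamic kinetic resolution). This should give the cis alcohol (3S,4S)-5-methoxy-7-(triisopropylsilyloxy)-3-[2,2-dimethyl-8-(triisopropylsilyloxy)-2H-chromen-6-yl]chroman-4-ol F3. Dess–Martin oxidation (CH2Cl2, 0 °C) leads back to 14.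

Step 10. Configurational integrity at C3 may be lost through boron-promoted enolisation of the chelated ketone, or the Lewis acid may open the pyran ring.

The fallback runs from 12 to 16 and moves the demethylation in front of the stereocentre. The phenol F1 described above is silylated (TIPSOTf, 2,6-lutidine, CH2Cl2) to 1-[2-methoxy-4,6-bis(triisopropylsilyloxy)phenyl]-2-[2,2-dimethyl-8-(triisopropylsilyloxy)-2H-chromen-6-yl]ethan-1-one F4. Diazo transfer as in step 8 gives 2-diazo-1-[2-methoxy-4,6-bis(triisopropylsilyloxy)phenyl]-2-[2,2-dimethyl-8-(triisopropylsilyloxy)-2H-chromen-6-yl]ethan-1-one F5. The insertion of step 9, now into the only OMe group left, should give (3S)-5,7-bis(triisopropylsilyloxy)-3-[2,2-dimethyl-8-(triisopropylsilyloxy)-2H-chromen-6-yl]chroman-4-one F6. One treatment with HF·pyridine as in step 11 gives 16, so no Lewis acid meets the stereocentre.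

Step 7. The electron-rich bromide may couple slowly with the enolate, a second arylation may occur, or the base may cleave a silyl ether at 90 °C.

The fallback runs from 11 (with 4 from step 2) to 12 and replaces the cross-coupling by a carbonyl addition. Bromine–lithium exchange (n-BuLi, THF, −78 °C) gives [2,2-dimethyl-8-(triisopropylsilyloxy)-2H-chromen-6-yl]lithium F7. This opens ethylene oxide (BF3·OEt2, −78 °C) to 2-[2,2-dimethyl-8-(triisopropylsilyloxy)-2H-chromen-6-yl]ethan-1-ol F8. Dess–Martin oxidation gives 2-[2,2-dimethyl-8-(triisopropylsilyloxy)-2H-chromen-6-yl]acetaldehyde F9. Addition of aryllithium 4 (−78 °C) gives racemic 1-[2,6-dimethoxy-4-(triisopropylsilyloxy)phenyl]-2-[2,2-dimethyl-8-(triisopropylsilyloxy)-2H-chromen-6-yl]ethan-1-ol F10, and a second Dess–Martin oxidation gives 12.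

**Further compounds**

F1 | step 9 | 1-[2-hydroxy-6-methoxy-4-(triisopropylsilyloxy)phenyl]-2-[2,2-dimethyl-8-(triisopropylsilyloxy)-2H-chromen-6-yl]ethan-1-one | COc1cc(O[Si](C(C)C)(C(C)C)C(C)C)cc(O)c1C(=O)Cc1cc2C=CC(C)(C)Oc2c(O[Si](C(C)C)(C(C)C)C(C)C)c1
F2 | step 9 | 5-methoxy-7-(triisopropylsilyloxy)-3-[2,2-dimethyl-8-(triisopropylsilyloxy)-2H-chromen-6-yl]-4H-chromen-4-one | COc1cc(O[Si](C(C)C)(C(C)C)C(C)C)cc2occ(-c3cc4C=CC(C)(C)Oc4c(O[Si](C(C)C)(C(C)C)C(C)C)c3)c(=O)c12
F3 | step 9 | (3S,4S)-5-methoxy-7-(triisopropylsilyloxy)-3-[2,2-dimethyl-8-(triisopropylsilyloxy)-2H-chromen-6-yl]chroman-4-ol (cis) | CC1(C)C=Cc2cc([C@H]3COc4cc(O[Si](C(C)C)(C(C)C)C(C)C)cc(OC)c4[C@H]3O)cc(O[Si](C(C)C)(C(C)C)C(C)C)c2O1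
F4 | step 10 | 1-[2-methoxy-4,6-bis(triisopropylsilyloxy)phenyl]-2-[2,2-dimethyl-8-(triisopropylsilyloxy)-2H-chromen-6-yl]ethan-1-one | COc1cc(O[Si](C(C)C)(C(C)C)C(C)C)cc(O[Si](C(C)C)(C(C)C)C(C)C)c1C(=O)Cc1cc2C=CC(C)(C)Oc2c(O[Si](C(C)C)(C(C)C)C(C)C)c1
F5 | step 10 | 2-diazo-1-[2-methoxy-4,6-bis(triisopropylsilyloxy)phenyl]-2-[2,2-dimethyl-8-(triisopropylsilyloxy)-2H-chromen-6-yl]ethan-1-one | COc1cc(O[Si](C(C)C)(C(C)C)C(C)C)cc(O[Si](C(C)C)(C(C)C)C(C)C)c1C(=O)C(=[N+]=[N-])c1cc2C=CC(C)(C)Oc2c(O[Si](C(C)C)(C(C)C)C(C)C)c1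
F6 | step 10 | (3S)-5,7-bis(triisopropylsilyloxy)-3-[2,2-dimethyl-8-(triisopropylsilyloxy)-2H-chromen-6-yl]chroman-4-one | CC1(C)C=Cc2cc([C@H]3COc4cc(O[Si](C(C)C)(C(C)C)C(C)C)cc(O[Si](C(C)C)(C(C)C)C(C)C)c4C3=O)cc(O[Si](C(C)C)(C(C)C)C(C)C)c2O1
F7 | step 7 | [2,2-dimethyl-8-(triisopropylsilyloxy)-2H-chromen-6-yl]lithium | [Li]c1cc2C=CC(C)(C)Oc2c(O[Si](C(C)C)(C(C)C)C(C)C)c1
F8 | step 7 | 2-[2,2-dimethyl-8-(triisopropylsilyloxy)-2H-chromen-6-yl]ethan-1-ol | OCCc1cc2C=CC(C)(C)Oc2c(O[Si](C(C)C)(C(C)C)C(C)C)c1
F9 | step 7 | 2-[2,2-dimethyl-8-(triisopropylsilyloxy)-2H-chromen-6-yl]acetaldehyde | O=CCc1cc2C=CC(C)(C)Oc2c(O[Si](C(C)C)(C(C)C)C(C)C)c1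
F10 | step 7 | 1-[2,6-dimethoxy-4-(triisopropylsilyloxy)phenyl]-2-[2,2-dimethyl-8-(triisopropylsilyloxy)-2H-chromen-6-yl]ethan-1-ol (racemic) | COc1cc(O[Si](C(C)C)(C(C)C)C(C)C)cc(OC)c1C(O)Cc1cc2C=CC(C)(C)Oc2c(O[Si](C(C)C)(C(C)C)C(C)C)c1
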